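**Retrosynthetic overview**
- Carbon frame: 2-allylphenol (1, ring A) and methacrolein (2) are joined by cross-metathesis to the (E)-enal 3.
- Key disconnection, ring O–C2 bond: the phenol of 3 closes the dihydrofuran ring B by an amine-catalysed 5-exo oxa-Michael addition with α-protonation (aldehyde 4), setting both stereocentres; reduction gives alcohol 5. Ring B is the only ring formed.
- Arene handle: para-bromination of 5 gives 6.
- Ester C–O bond: Mitsunobu coupling of 6 with p-coumaric acid (7, ring C bought) gives 8.
- Acrylic acid arm: Heck reaction of 8 with acrylic acid (9) gives the target 10.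

Assumption: the target is the (S,S) isomer as read from the SMILES (ring C2 S, side-chain carbon S); the facial sense of the amine catalyst in step 2 is not asserted.

Step 1
Reactants: 1 2-allylphenol; 2 methacrolein (2-methylprop-2-enal, 5 equiv)
Product: 3 (2E)-4-(2-hydroxyphenyl)-2-methylbut-2-enal
Conditions: second-generation Hoveyda–Grubbs catalyst RuCl2(H2IMes)(=CH-C6H4-2-OiPr) (5 mol %), 1,4-benzoquinone (10 mol %), CH2Cl2, 40 °C
Reagents that add atoms: none
Why: Olefin cross-metathesis of a terminal alkene with methacrolein, which homodimerises slowly, is driven by loss of ethene and gives the thermodynamically preferred (E)-trisubstituted enal, while benzoquinone suppresses allyl-to-propenyl isomerisation.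

Step 2
Reactants: 3 (2E)-4-(2-hydroxyphenyl)-2-methylbut-2-enal
Product: 5 (2S)-2-[(2S)-2,3-dihydro-1-benzofuran-2-yl]propan-1-ol, via aldehyde 4 (not isolated)
Conditions: 9-amino-9-deoxy-epi-quinidine or 9-amino-9-deoxy-epi-quinine (20 mol %, whichever quasi-enantiomer leads to (S) at ring C2), 2-nitrobenzoic acid (40 mol %), toluene, 0 °C; cold 0.5 M citric acid wash; then NaBH4, MeOH, −40 → 0 °C
Reagents that add atoms: none
Why: Proposed new method: the cinchona primary amine condenses with the α-branched enal (where secondary amines fail for steric reasons) to give an (E)-iminium ion, the tethered phenol adds 5-exo-trig to the β-carbon on the face left open by the quinuclidinium carboxylate ion pair, making the ring O–C2 bond and setting C2 as (S), and the resulting enamine is protonated at the α-carbon anti to the ring CH2 with the new C–O bond in the enamine plane (inside-alkoxy 1,2-induction), giving the syn O/CH3 relationship, i.e. the (S) side-chain carbon once NaBH4 reduction of aldehyde 4 has frozen both centres against α-epimerisation and retro-oxa-Michael opening; the closest known reactions are primary-amine iminium-catalysed sulfa-Michael/protonation cascades of α-branched enals and amine-catalysed intramolecular oxa-Michael cyclisations of phenols onto enones, but a phenol oxa-Michael/protonation onto an α-methyl enal that closes a dihydrobenzofuran with two new stereocentres has not been described.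

Step 3
Reactants: 5 (2S)-2-[(2S)-2,3-dihydro-1-benzofuran-2-yl]propan-1-ol
Product: 6 (2S)-2-[(2S)-5-bromo-2,3-dihydro-1-benzofuran-2-yl]propan-1-ol
Conditions: NBS (1.05 equiv), MeCN, 0 °C → rt
Reagents that add atoms: N-bromosuccinimide (NBS), O=C1CCC(=O)N1Br
Why: Electrophilic aromatic bromination of the alkyl aryl ether goes para to the ring oxygen (C5), the primary alcohol is inert and no stereocentre is touched.

Step 4
Reactants: 6 (2S)-2-[(2S)-5-bromo-2,3-dihydro-1-benzofuran-2-yl]propan-1-ol; 7 p-coumaric acid ((2E)-3-(4-hydroxyphenyl)prop-2-enoic acid)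
Product: 8 (2S)-2-[(2S)-5-bromo-2,3-dihydro-1-benzofuran-2-yl]propyl (2E)-3-(4-hydroxyphenyl)prop-2-enoate
Conditions: PPh3 (1.3 equiv), DIAD (1.3 equiv), THF, 0 °C → rt
Reagents that add atoms: none
Why: Mitsunobu esterification activates the primary alcohol rather than the acid, so the carboxylate (pKa about 4.5) is alkylated in preference to the unprotected phenol (pKa about 9), the acid cannot self-acylate, and substitution at CH2 leaves both stereocentres untouched.

Step 5
Reactants: 8 (2S)-2-[(2S)-5-bromo-2,3-dihydro-1-benzofuran-2-yl]propyl (2E)-3-(4-hydroxyphenyl)prop-2-enoate; 9 acrylic acid (prop-2-enoic acid, 3 equiv)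
Product: 10 (2E)-3-[(2S)-2-[(2S)-1-{[(2E)-3-(4-hydroxyphenyl)prop-2-enoyl]oxy}propan-2-yl]-2,3-dihydro-1-benzofuran-5-yl]prop-2-enoic acid
Conditions: Pd(OAc)2 (5 mol %), P(o-tol)3 (12 mol %), Et3N (4 equiv), DMF, 100 °C; dilute HCl work-up
Reagents that add atoms: none
Why: Mizoroki–Heck reaction: zerovalent palladium formed in situ adds oxidatively to the aryl bromide, inserts into the acrylate far faster than into the 1,2-disubstituted coumarate alkene, and β-hydride elimination gives the (E)-cinnamic acid, with the ester and free phenol tolerated by Et3N.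

**Compound list**
1 | 2-allylphenol (2-(prop-2-en-1-yl)phenol) | C=CCc1ccccc1O | starting material
2 | methacrolein (2-methylprop-2-enal) | CC(=C)C=O | starting material
3 | (2E)-4-(2-hydroxyphenyl)-2-methylbut-2-enal | O=C/C(C)=C/Cc1ccccc1O | intermediate
4 | (2R)-2-[(2S)-2,3-dihydro-1-benzofuran-2-yl]propanal | C[C@@H](C=O)[C@@H]1Cc2ccccc2O1 | intermediate
5 | (2S)-2-[(2S)-2,3-dihydro-1-benzofuran-2-yl]propan-1-ol | C[C@@H](CO)[C@@H]1Cc2ccccc2O1 | intermediate
6 | (2S)-2-[(2S)-5-bromo-2,3-dihydro-1-benzofuran-2-yl]propan-1-ol | C[C@@H](CO)[C@@H]1Cc2cc(Br)ccc2O1 | intermediate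
7 | p-coumaric acid ((2E)-3-(4-hydroxyphenyl)prop-2-enoic acid) | OC(=O)/C=C/c1ccc(O)cc1 | starting material
8 | (2S)-2-[(2S)-5-bromo-2,3-dihydro-1-benzofuran-2-yl]propyl (2E)-3-(4-hydroxyphenyl)prop-2-enoate | C[C@@H](COC(=O)/C=C/c1ccc(O)cc1)[C@@H]1Cc2cc(Br)ccc2O1 | intermediate
9 | acrylic acid (prop-2-enoic acid) | C=CC(=O)O | starting material
10 | (2E)-3-[(2S)-2-[(2S)-1-{[(2E)-3-(4-hydroxyphenyl)prop-2-enoyl]oxy}propan-2-yl]-2,3-dihydro-1-benzofuran-5-yl]prop-2-enoic acid | C[C@@H](COC(=O)/C=C/c1ccc(O)cc1)[C@@H]1Cc2cc(/C=C/C(=O)O)ccc2O1 | target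

**Count and risks**
Total steps: 5. Longest linear sequence: 5 (1 → 3 → 5 → 6 → 8 → 10).

Steps most likely to fail:

Step 2 (the new oxa-Michael/protonation). The risks are low ee at C2, low syn/anti ratio in the protonation, and erosion by enamine re-formation or retro-oxa-Michael opening before reduction. The fallback uses known chemistry, sets out from 3 and comes back at 5. Luche reduction of 3 (NaBH4, CeCl3·7H2O, MeOH, 0 °C) gives (2E)-4-(2-hydroxyphenyl)-2-methylbut-2-en-1-ol F1. Acetylation of the primary alcohol only (vinyl acetate, immobilised Candida antarctica lipase B) gives (2E)-4-(2-hydroxyphenyl)-2-methylbut-2-en-1-yl acetate F2. Palladium-catalysed asymmetric intramolecular allylic etherification (Pd2(dba)3·CHCl3, the enantiomer of the DACH-phenyl Trost ligand that delivers the (S) ether, Et3N, CH2Cl2) closes ring B to (2S)-2-(prop-1-en-2-yl)-2,3-dihydro-1-benzofuran F3. Hydroboration of the isopropenyl group with catecholborane and RhCl(PPh3)3, then NaOH/H2O2, gives 5; the rhodium-catalysed variant is the syn-selective one for 1,1-disubstituted allylic ethers, which is the relationship needed here.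

Step 1 (cross-metathesis). The free ortho-phenol can bind ruthenium and promote isomerisation to 2-propenylphenol, and methacrolein is a sluggish partner. The fallback replaces metathesis by carbonyl olefination, sets out from 1 and comes back at 3. Ozonolysis of 1 (O3, CH2Cl2/MeOH, −78 °C; Me2S) gives (2-hydroxyphenyl)acetaldehyde as its lactol 2,3-dihydro-1-benzofuran-2-ol F4. Wittig reaction of the lactol with the stabilised ylide 2-(triphenylphosphoranylidene)propanal (toluene, 80 °C, catalytic benzoic acid) gives 3 as the (E)-enal.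

Step 5 (late Heck reaction). The aryl bromide is electron-rich, and a free phenol and a second enoate are present. The fallback forms the C–C bond before the ester and ends with a deprotection; it sets out from 6 and comes back at 10. Heck reaction of 6 with tert-butyl acrylate (Pd(OAc)2, P(o-tol)3, Et3N, DMF, 100 °C) gives tert-butyl (2E)-3-[(2S)-2-[(2S)-1-hydroxypropan-2-yl]-2,3-dihydro-1-benzofuran-5-yl]prop-2-enoate F5. Mitsunobu coupling with 7 (PPh3, DIAD, THF) gives tert-butyl (2E)-3-[(2S)-2-[(2S)-1-{[(2E)-3-(4-hydroxyphenyl)prop-2-enoyl]oxy}propan-2-yl]-2,3-dihydro-1-benzofuran-5-yl]prop-2-enoate F6. TFA in CH2Cl2 at 0 °C → rt cleaves the tert-butyl ester to 10.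

**Further compounds**
F1 | step 2 | (2E)-4-(2-hydroxyphenyl)-2-methylbut-2-en-1-ol | OC/C(C)=C/Cc1ccccc1O
F2 | step 2 | (2E)-4-(2-hydroxyphenyl)-2-methylbut-2-en-1-yl acetate | CC(=O)OC/C(C)=C/Cc1ccccc1O
F3 | step 2 | (2S)-2-(prop-1-en-2-yl)-2,3-dihydro-1-benzofuran | CC(=C)[C@@H]1Cc2ccccc2O1
F4 | step 1 | 2,3-dihydro-1-benzofuran-2-ol | OC1Cc2ccccc2O1
F5 | step 5 | tert-butyl (2E)-3-[(2S)-2-[(2S)-1-hydroxypropan-2-yl]-2,3-dihydro-1-benzofuran-5-yl]prop-2-enoate | C[C@@H](CO)[C@@H]1Cc2cc(/C=C/C(=O)OC(C)(C)C)ccc2O1
F6 | step 5 | tert-butyl (2E)-3-[(2S)-2-[(2S)-1-{[(2E)-3-(4-hydroxyphenyl)prop-2-enoyl]oxy}propan-2-yl]-2,3-dihydro-1-benzofuran-5-yl]prop-2-enoate | C[C@@H](COC(=O)/C=C/c1ccc(O)cc1)[C@@H]1Cc2cc(/C=C/C(=O)OC(C)(C)C)ccc2O1
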